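# Proposed total synthesis of CNP0205451.4

## Structural features

The target is a biflavanoid in which C4 of an upper 2,3-trans-3,4-trans 4-arylflavan-3-ol (ring A with one hydroxyl at C7, ring B a pyrogallol, pyran ring C) is bonded to C2′ of the pyrogallol ring B of a lower 2,3-trans-3,4-trans flavan-3,4-diol, whose ring A also carries a single C7 hydroxyl. The lower ring B is therefore a pentasubstituted hub arene: C1′ bears the lower C2, the neighbouring C2′ bears the upper C4, and C3′–C5′ bear hydroxyls. There are six stereocentres in two contiguous triads, upper C2(R)–C3(S)–C4(S) and lower C2(R)–C3(S)–C4(R); the flat hub ring lies between them, so neither triad can steer the other. The fragile groups are the eight phenols (two air-sensitive pyrogallols), the lower C4 benzylic alcohol, which lies para to a ring A oxygen and is easily ionised or hydrogenolysed, and the two cyclic benzylic ether bonds C2–O1. The real difficulty is the crowded bond between the upper C4 stereocentre and a hub carbon flanked on both sides, together with absolute control at that C4. The chosen key step uses the fact that upper C4 carries ring A with O1 ortho to it: once ionised, C4 is the methide carbon of an o-quinone methide, O1=C8a–C4a=C4 is a heterodiene, and C2 and C3 of ring C are the two carbons of an aryl alkyne. Ring C can thus be annulated onto a C4–C2′ bond that is made beforehand by a plain carbonyl addition.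

## Logic of the disconnections

**26 from 25.** The lower C4–H bond is cut (alcohol back to ketone). This carbinol is the most labile function, so it is made last. 25 has one stereocentre fewer and a robust carbonyl. The forward step must deliver hydride to one face of a ketone in an unprotected polyphenol without acid.

**25 from 24.** Nine O–CH2Ph bonds are cut. One kind of protecting group for the eight phenols and the upper C3 hydroxyl allows a single deprotection. The hydrogenolysis must spare the carbonyl and both C2–O1 bonds, and it precedes the reduction so that no benzylic alcohol is exposed to it.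

**24 from 22, through 23.** The lower O1–C2 bond is cut. Ring closure by a phenol onto an epoxide is stereospecific, so the two lower stereocentres are traced back to one epoxide. The forward step needs 6-endo opening at the benzylic carbon with inversion, and a phenol protecting group that comes off under the conditions of the closure.

**22 from 21, and 21 from 17 and 20.** The two epoxide C–O bonds are cut, then the Cα=Cβ bond. This divides the molecule into the complete upper half and a simple acetophenone. The epoxidation must be controlled by the reagent, because the upper triad is remote; the condensation must tolerate an ortho-substituted aldehyde.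

**20 from 19 from 18.** Two O–C bonds are cut (methoxymethyl, benzyl). The forward steps rely on the different acidity of the two hydroxyls of 18.

**17 from 15 through 16, and 15 from 14.** The C1′–CHO bond is cut back to C1′–Br, and the C3 O–benzyl bond is cut. The bromine is a compact, inert placeholder for the one-carbon link to the lower unit. The C3 hydroxyl must be capped before the formyl group appears, since the two would form a six-membered lactol.

**14 from 12, through 13.** The C3–O and C2–H bonds are cut. Three stereocentres are reduced to one, carried by a cyclic enol ether. The forward hydroboration must place boron at C3 and add anti to the C4 aryl.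

**12 from 8 and 10, through 11.** The C3–C4 and O1–C2 bonds are cut, which takes ring C apart into an o-hydroxybenzhydrol and an aryl alkyne. The forward annulation must be regioselective and must select one face of the methide carbon.

**8 from 5 and 2, through 6 and 7.** The C4–C2′ bond is cut. The most hindered bond of the target is thus made as an aryl-metal addition to an aldehyde, before any stereocentre exists. The forward step needs metalation of 5 between bromine and oxygen, and a way to carry the phenol of 2 without a protecting group that would need acid for removal.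

**5 from 4 from 3; 2 from 1; 10 from 9.** O–C cuts and a one-carbon homologation lead to commercial materials.

## Other disconnections considered

**Alternative 1:** The cut lies inside the hub arene (C2′–C3′), so lower ring B is built on the upper flavan.
- **Forward key step:** the 4-alkenyl-2,3-bis(benzyloxy)cyclobutenone A2, whose alkene already joins upper C4 to the future C1′ with its silyloxymethyl group, is heated (toluene or xylene, 110–140 °C). Four-electron ring opening gives a dienylketene, six-electron electrocyclisation forms C2′–C3′, and tautomerisation gives the phenol A1. Benzylation of the new phenol, desilylation and oxidation would lead to 17.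
- **In favour:** the substitution pattern of the hub ring follows from the connectivity of A2, with no bond formed at a flanked aromatic carbon and no aryl metal next to a bromine. The reaction is thermal and neutral, and the C1′ carbon is already in place.
- **Against:** A2 needs the upper flavan with C4 already configured and bearing a trisubstituted alkenyl group, so the central stereochemical problem is moved elsewhere and not solved. 4-Monosubstituted 2,3-dialkoxycyclobutenones without a 4-hydroxyl are less accessible than squarate adducts, which would leave an extra oxygen at C6′. The alkenyl group prefers outward rotation on ring opening, so the productive isomer is reached only through reversible opening.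
- **Comparison:** on structure, A1 is the equal or the better of the chosen plan for the hub ring itself. On mechanism, its pericyclic cascade rests on firmer ground than the untested enantioselective annulation, and that is a point in its favour. On step economy it is clearly worse: it creates no stereocentre and should need well over twenty operations.

**Alternative 2:** The cut is C4–C4a of the upper unit.
- **Forward key step:** the trans-epoxide A4, an aryl ether of 3-benzyloxyphenol, is treated with BF3·OEt2 at low temperature. The ring A carbon para to the benzyloxy group opens the epoxide at its benzylic carbon with inversion, closing ring C and freeing the C3 hydroxyl to give A3.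
- **In favour:** the closure is stereospecific, so a trans-epoxide gives the 3,4-trans relation. The absolute configuration can come from established asymmetric epoxidation. A3 is identical with 14, so this plan would replace steps 4–7 and need no hydroboration.
- **Against:** A4 must be made as one stereoisomer with three open-chain stereocentres. Its aryl ether carbon is benzylic and, before epoxidation, also allylic, and therefore prone to racemisation during etherification. The epoxidation must be diastereoselective relative to that centre. In the closure, the cation-like carbon sits next to a twisted 2-bromo-6-alkoxyaryl ring that stabilises it poorly, so a hydride or aryl shift to a ketone and attack at the ring A carbon between the two oxygens would compete.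
- **Comparison:** on structure the two plans are equal after A3. On mechanism the alternative is better in needing no new catalytic asymmetric reaction, but it concentrates more selectivity questions in one step. On step economy it is worse, since A4 should take about twice as many operations as 8 and 10 together.

**Alternative 3:** The cut is the lower O1–C2 bond.
- **Forward key step:** mild acid removes the methoxymethyl group of A6, and the freed phenol opens the epoxy ketone at its benzylic carbon with inversion to give the trans-dihydroflavonol A5.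
- **In favour:** the closure is stereospecific, convergent and late. It sets two lower stereocentres under reagent control, independent of the upper triad.
- **Against, as a strategy:** it builds one C–O bond of the lower unit only, and leaves open how the upper triad and the crowded C4–C2′ bond are made, which is the harder half of the problem.
- **Comparison:** this is not a rival. A6 is identical with 22 and A5 with 24, and the chosen plan contains this very closure as step 14. On structure and mechanism the two are equal at that stage; the plans differ only in which step is taken as strategy-defining. The alternative has no advantage in step count, because everything up to 17 is still required.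

Key step: step 6

**Remarks on the chemistry (assumptions):**
- A check of the descriptors shows that the chromene 12 must be (4S) to lead to the (2R,3S,4S) upper unit; the lower unit of the target is (2R,3S,4R).
- The phenol of 8 is never protected: aldehyde 2 is used as its lithium phenolate 7. This avoids a protecting group whose acidic removal would ionise the benzhydrol too early, and it saves two steps.
- All eight phenols and the upper C3 hydroxyl are carried as benzyl ethers, and the bromine of 8 is kept as the C1′ handle.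

## Route

**Step 1**
Reactants: 1 2,4-dihydroxybenzaldehyde
Product: 2 4-(benzyloxy)-2-hydroxybenzaldehyde
Conditions: BnBr (1.05 equiv), NaHCO3, KI (cat.), MeCN, 80 °C
Reagents that add atoms: benzyl bromide, BrCc1ccccc1
Why: Williamson etherification; the 2-hydroxyl is held in a hydrogen bond to the formyl oxygen and is the weaker acid, so the mild base should alkylate only the 4-hydroxyl.

**Step 2**
Reactants: 3 5-bromo-1,2,3-trimethoxybenzene
Product: 4 5-bromobenzene-1,2,3-triol
Conditions: BBr3 (3.5 equiv), CH2Cl2, −78 °C → rt; then H2O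
Reagents that add atoms: none
Why: Lewis acid-mediated cleavage of aryl methyl ethers (BBr3 demethylation); the aryl bromide is inert and the methyl groups leave as bromomethane.

**Step 3**
Reactants: 4 5-bromobenzene-1,2,3-triol
Product: 5 5-bromo-1,2,3-tris(benzyloxy)benzene
Conditions: BnBr (3.3 equiv), K2CO3, DMF, 60 °C, argon
Reagents that add atoms: benzyl bromide, BrCc1ccccc1
Why: Threefold Williamson etherification, run under argon because the pyrogallol is air-sensitive in base; benzyl is chosen so that all ethers fall in one hydrogenolysis at the end.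

**Step 4**
Reactants: 5 5-bromo-1,2,3-tris(benzyloxy)benzene; 2 4-(benzyloxy)-2-hydroxybenzaldehyde
Product: 8 5-(benzyloxy)-2-{[6-bromo-2,3,4-tris(benzyloxy)phenyl](hydroxy)methyl}phenol (racemic), via aryllithium 6 (not isolated), via lithium phenolate 7 (not isolated)
Conditions: 5 (1.2 equiv), LiN(i-Pr)2 (1.25 equiv), THF, −78 °C, 1 h; then 7 [from 2 and LiN(SiMe3)2 (1.0 equiv), THF, −78 °C] by cannula, −78 → −40 °C; aq NH4Cl
Reagents that add atoms: none
Why: Directed ortho-lithiation removes the proton between bromine and an ether oxygen, the most acidic ring position, and the aryllithium 6 adds to the formyl group of 7 (1,2-addition); carrying the aldehyde as its phenolate masks the acidic hydroxyl without a protecting group, and the racemic carbinol centre is erased in step 6.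

**Step 5**
Reactants: 9 3,4,5-tris(benzyloxy)benzaldehyde
Product: 10 5-ethynyl-1,2,3-tris(benzyloxy)benzene
Conditions: dimethyl (1-diazo-2-oxopropyl)phosphonate (1.3 equiv), K2CO3 (2 equiv), MeOH/THF, rt
Reagents that add atoms: dimethyl (1-diazo-2-oxopropyl)phosphonate, CC(=O)C(=[N+]=[N-])P(=O)(OC)OC
Why: Seyferth–Gilbert homologation in the Ohira–Bestmann variant: methanolysis of the reagent gives the diazomethylphosphonate anion, which olefinates the aldehyde to a diazoalkene that loses N2 and rearranges to the terminal alkyne; benzyl ethers are untouched.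

**Step 6**
Reactants: 8 5-(benzyloxy)-2-{[6-bromo-2,3,4-tris(benzyloxy)phenyl](hydroxy)methyl}phenol; 10 5-ethynyl-1,2,3-tris(benzyloxy)benzene
Product: 12 (4S)-7-(benzyloxy)-4-[6-bromo-2,3,4-tris(benzyloxy)phenyl]-2-[3,4,5-tris(benzyloxy)phenyl]-4H-chromene, via o-quinone methide 11 (not isolated)
Conditions: 10 (2 equiv), (R)-3,3′-bis(2,4,6-triisopropylphenyl)-1,1′-binaphthyl-2,2′-diyl N-triflylphosphoramide (10 mol %), 4 Å molecular sieves, PhCF3, −20 °C → rt
Reagents that add atoms: none
Why: Proposed new method: the strong chiral Brønsted acid should dehydrate 8 through its doubly benzylic cation, stabilised by the para benzyloxy group and the ortho hydroxyl of ring A, to the o-quinone methide 11, held as a hydrogen-bonded contact ion pair with the phosphoramide anion. The unsubstituted alkyne carbon of 10 then attacks the methide carbon and forms C3–C4, leaving the positive charge on the aryl-bearing carbon as a vinyl cation; the phenolic oxygen, still held by the anion, captures this cation and forms O1–C2, so the overall change is a stepwise polar [4+2] annulation (an oxa-Diels–Alder reaction of inverse electron demand if the two bonds form together). Ring C closes as a six-membered ring by oxygen attack on the digonal cationic carbon, with the new C2=C3 bond inside the ring (6-endo with respect to the former alkyne). The closest known reaction types are the racemic acid-catalysed annulation of o-hydroxybenzyl alcohols with aryl alkynes to 2,4-diaryl-4H-chromenes and chiral phosphoric acid-catalysed [4+2] reactions of o-quinone methides with alkenes; the enantioselective use of an alkyne is the untested element. C4 is the only new stereocentre and is fixed in the irreversible C–C bond formation by the chiral anion, whose 3,3′-aryl groups should shield one face of the methide carbon; which hand of the catalyst leads to (4S) has to be settled in a first screen, and its mirror image is available. Regiochemistry needs attack by the terminal carbon and is secured by the polarisation of 10, since only this mode places the cation next to the aryl ring with its para oxygen. Chemoselectivity is helped by the substrate: both positions ortho to the methide carbon on the hub ring are substituted (Br and OBn), so the usual indene-forming Friedel–Crafts closure of the vinyl cation is blocked, and the bromine is inert. Molecular sieves take up the water released, and the excess of 10 limits self-condensation of 11 with the electron-rich ring A of 8.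

**Step 7**
Reactants: 12 (4S)-7-(benzyloxy)-4-[6-bromo-2,3,4-tris(benzyloxy)phenyl]-2-[3,4,5-tris(benzyloxy)phenyl]-4H-chromene
Product: 14 (2R,3S,4S)-7-(benzyloxy)-4-[6-bromo-2,3,4-tris(benzyloxy)phenyl]-2-[3,4,5-tris(benzyloxy)phenyl]chroman-3-ol, via C3-alkylborane 13 (not isolated)
Conditions: BH3·THF (3 equiv), THF, 0 °C → rt; then aq NaOH, H2O2, 0 °C → rt
Reagents that add atoms: hydrogen peroxide, OO
Why: Hydroboration–oxidation of a cyclic enol ether: boron goes to C3 (β to O1 and away from the C2 aryl, both electronic preferences agree), B and H add syn on the face opposite the pseudoaxial C4 aryl, and oxidation replaces boron by hydroxyl with retention, so C3–OH ends trans to the C4 aryl and the C2 aryl trans to C3–OH; the whole (2R,3S,4S) triad follows from the one centre set in step 6.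

**Step 8**
Reactants: 14 (2R,3S,4S)-7-(benzyloxy)-4-[6-bromo-2,3,4-tris(benzyloxy)phenyl]-2-[3,4,5-tris(benzyloxy)phenyl]chroman-3-ol
Product: 15 (2R,3S,4S)-3,7-bis(benzyloxy)-4-[6-bromo-2,3,4-tris(benzyloxy)phenyl]-2-[3,4,5-tris(benzyloxy)phenyl]chromane
Conditions: NaH, BnBr, Bu4NI (cat.), DMF, 0 °C → rt
Reagents that add atoms: benzyl bromide, BrCc1ccccc1
Why: Williamson etherification of the secondary alkoxide; the cap is needed because a free C3 hydroxyl would form a six-membered lactol with the C1′ aldehyde of 17 and would compete as an internal nucleophile for the epoxide in step 14.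

**Step 9**
Reactants: 15 (2R,3S,4S)-3,7-bis(benzyloxy)-4-[6-bromo-2,3,4-tris(benzyloxy)phenyl]-2-[3,4,5-tris(benzyloxy)phenyl]chromane
Product: 17 3,4,5-tris(benzyloxy)-2-[(2R,3S,4S)-3,7-bis(benzyloxy)-2-[3,4,5-tris(benzyloxy)phenyl]chroman-4-yl]benzaldehyde, via aryllithium 16 (not isolated)
Conditions: n-BuLi (1.2 equiv), THF, −78 °C, 15 min; DMF (5 equiv), −78 → 0 °C; aq NH4Cl
Reagents that add atoms: N,N-dimethylformamide, CN(C)C=O
Why: Bromine–lithium exchange is faster than any deprotonation at −78 °C, and the aryllithium 16 is formylated by DMF (Bouveault aldehyde synthesis), the tetrahedral adduct collapsing on work-up; no stereocentre is touched.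

**Step 10**
Reactants: 18 2,4-dihydroxyacetophenone
Product: 19 1-[4-(benzyloxy)-2-hydroxyphenyl]ethan-1-one
Conditions: BnBr (1.05 equiv), K2CO3, acetone, reflux
Reagents that add atoms: benzyl bromide, BrCc1ccccc1
Why: Williamson etherification; the 2-hydroxyl is hydrogen-bonded to the ketone and stays free with one equivalent of halide.

**Step 11**
Reactants: 19 1-[4-(benzyloxy)-2-hydroxyphenyl]ethan-1-one
Product: 20 1-[4-(benzyloxy)-2-(methoxymethoxy)phenyl]ethan-1-one
Conditions: NaH (1.1 equiv), MeOCH2Cl, DMF, 0 °C → rt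
Reagents that add atoms: chloromethyl methyl ether, COCCl
Why: O-Alkylation of the sodium phenoxide to the methoxymethyl acetal; the group survives the basic steps 12 and 13 and is removed by the same acid that triggers ring closure in step 14.

**Step 12**
Reactants: 17 3,4,5-tris(benzyloxy)-2-[(2R,3S,4S)-3,7-bis(benzyloxy)-2-[3,4,5-tris(benzyloxy)phenyl]chroman-4-yl]benzaldehyde; 20 1-[4-(benzyloxy)-2-(methoxymethoxy)phenyl]ethan-1-one
Product: 21 (2E)-1-[4-(benzyloxy)-2-(methoxymethoxy)phenyl]-3-{3,4,5-tris(benzyloxy)-2-[(2R,3S,4S)-3,7-bis(benzyloxy)-2-[3,4,5-tris(benzyloxy)phenyl]chroman-4-yl]phenyl}prop-2-en-1-one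
Conditions: KOH (50% aq), EtOH/THF, rt → 40 °C
Reagents that add atoms: none
Why: Claisen–Schmidt condensation (crossed aldol, then dehydration): 17 cannot enolise, the enolate of 20 adds to it, and the thermodynamically favoured (E)-enone results; no stereocentre has an acidic hydrogen.

**Step 13**
Reactants: 21 (2E)-1-[4-(benzyloxy)-2-(methoxymethoxy)phenyl]-3-{3,4,5-tris(benzyloxy)-2-[(2R,3S,4S)-3,7-bis(benzyloxy)-2-[3,4,5-tris(benzyloxy)phenyl]chroman-4-yl]phenyl}prop-2-en-1-one
Product: 22 [4-(benzyloxy)-2-(methoxymethoxy)phenyl][(2R,3S)-3-{3,4,5-tris(benzyloxy)-2-[(2R,3S,4S)-3,7-bis(benzyloxy)-2-[3,4,5-tris(benzyloxy)phenyl]chroman-4-yl]phenyl}oxiran-2-yl]methanone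
Conditions: immobilised poly-L-leucine, urea–H2O2, DBU, THF, rt
Reagents that add atoms: hydrogen peroxide (used as its urea adduct), OO
Why: Juliá–Colonna epoxidation: hydroperoxide adds conjugatively to the enone bound at the amino terminus of the helical peptide and the enolate closes to the trans-epoxide; poly-L-leucine is known to give the (αR,βS) epoxides of chalcones, and the upper triad lies behind the hub ring, too far away to matter, so the catalyst should choose the face.

**Step 14**
Reactants: 22 [4-(benzyloxy)-2-(methoxymethoxy)phenyl][(2R,3S)-3-{3,4,5-tris(benzyloxy)-2-[(2R,3S,4S)-3,7-bis(benzyloxy)-2-[3,4,5-tris(benzyloxy)phenyl]chroman-4-yl]phenyl}oxiran-2-yl]methanone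
Product: 24 (2R,3R)-7-(benzyloxy)-3-hydroxy-2-{3,4,5-tris(benzyloxy)-2-[(2R,3S,4S)-3,7-bis(benzyloxy)-2-[3,4,5-tris(benzyloxy)phenyl]chroman-4-yl]phenyl}chroman-4-one, via phenol epoxide 23 (not isolated)
Conditions: conc. HCl (cat.), MeOH/THF, 50 °C
Reagents that add atoms: none
Why: Acid-catalysed acetal cleavage frees the 2′-phenol (23), which opens the protonated epoxide at its benzylic carbon (preferred over the carbon next to the carbonyl) in a 6-endo closure with inversion, forming O1–C2 while C3 keeps its oxygen and configuration; the (αR,βS) epoxide therefore gives the (2R,3R) trans-dihydroflavonol, which is also the more stable diequatorial isomer.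

**Step 15**
Reactants: 24 (2R,3R)-7-(benzyloxy)-3-hydroxy-2-{3,4,5-tris(benzyloxy)-2-[(2R,3S,4S)-3,7-bis(benzyloxy)-2-[3,4,5-tris(benzyloxy)phenyl]chroman-4-yl]phenyl}chroman-4-one
Product: 25 (2R,3R)-2-{2-[(2R,3S,4S)-3,7-dihydroxy-2-(3,4,5-trihydroxyphenyl)chroman-4-yl]-3,4,5-trihydroxyphenyl}-3,7-dihydroxychroman-4-one
Conditions: H2 (1 atm), Pd(OH)2/C, THF/MeOH, rt
Reagents that add atoms: none
Why: Catalytic hydrogenolysis of all nine benzyl ethers under neutral conditions; it precedes the reduction so that no benzylic C4–O bond is present, the aryl ketone is a vinylogous ester deactivated by its ortho and para ring oxygens, and the cyclic C2–O1 bonds are not cleaved without acid.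

**Step 16**
Reactants: 25 (2R,3R)-2-{2-[(2R,3S,4S)-3,7-dihydroxy-2-(3,4,5-trihydroxyphenyl)chroman-4-yl]-3,4,5-trihydroxyphenyl}-3,7-dihydroxychroman-4-one
Product: 26 (2R,3S,4R)-2-{2-[(2R,3S,4S)-3,7-dihydroxy-2-(3,4,5-trihydroxyphenyl)chroman-4-yl]-3,4,5-trihydroxyphenyl}chromane-3,4,7-triol
Conditions: NaBH4, degassed MeOH, 0 °C, argon; AcOH to pH 6; Sephadex LH-20
Reagents that add atoms: none
Why: Hydride reduction of the chromanone carbonyl; NaBH4 adds along the axial direction of the half-chair and gives the equatorial C4 hydroxyl trans to the equatorial C3 hydroxyl, (4R), the established outcome for 2,3-trans-dihydroflavonols; degassed solvent, low temperature and a near-neutral work-up protect the pyrogallols and the acid-labile benzylic alcohol.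

## Compound list

1 | 2,4-dihydroxybenzaldehyde | O=Cc1ccc(O)cc1O | starting material
2 | 4-(benzyloxy)-2-hydroxybenzaldehyde | O=Cc1ccc(OCc2ccccc2)cc1O | intermediate
3 | 5-bromo-1,2,3-trimethoxybenzene | COc1cc(Br)cc(OC)c1OC | starting material
4 | 5-bromobenzene-1,2,3-triol | Oc1cc(Br)cc(O)c1O | intermediate
5 | 5-bromo-1,2,3-tris(benzyloxy)benzene | Brc1cc(OCc2ccccc2)c(OCc2ccccc2)c(OCc2ccccc2)c1 | intermediate
6 | [6-bromo-2,3,4-tris(benzyloxy)phenyl]lithium | [Li]c1c(Br)cc(OCc2ccccc2)c(OCc2ccccc2)c1OCc1ccccc1 | intermediate (not isolated)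
7 | lithium 5-(benzyloxy)-2-formylphenolate | [Li+].[O-]c1cc(OCc2ccccc2)ccc1C=O | intermediate (not isolated)
8 | 5-(benzyloxy)-2-{[6-bromo-2,3,4-tris(benzyloxy)phenyl](hydroxy)methyl}phenol, racemic at the carbinol carbon | Oc1cc(OCc2ccccc2)ccc1C(O)c1c(Br)cc(OCc2ccccc2)c(OCc2ccccc2)c1OCc1ccccc1 | intermediate
9 | 3,4,5-tris(benzyloxy)benzaldehyde | O=Cc1cc(OCc2ccccc2)c(OCc2ccccc2)c(OCc2ccccc2)c1 | starting material
10 | 5-ethynyl-1,2,3-tris(benzyloxy)benzene | C#Cc1cc(OCc2ccccc2)c(OCc2ccccc2)c(OCc2ccccc2)c1 | intermediate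
11 | (6E)-3-(benzyloxy)-6-{[6-bromo-2,3,4-tris(benzyloxy)phenyl]methylidene}cyclohexa-2,4-dien-1-one | Brc1cc(OCc2ccccc2)c(OCc2ccccc2)c(OCc2ccccc2)c1/C=C1/C(=O)C=C(OCc2ccccc2)C=C1 | intermediate (not isolated)
12 | (4S)-7-(benzyloxy)-4-[6-bromo-2,3,4-tris(benzyloxy)phenyl]-2-[3,4,5-tris(benzyloxy)phenyl]-4H-chromene | C(c1ccccc1)Oc1ccc2c(c1)OC(c1cc(OCc3ccccc3)c(OCc3ccccc3)c(OCc3ccccc3)c1)=C[C@@H]2c1c(Br)cc(OCc3ccccc3)c(OCc3ccccc3)c1OCc1ccccc1 | intermediate
13 | [(2S,3S,4S)-7-(benzyloxy)-4-[6-bromo-2,3,4-tris(benzyloxy)phenyl]-2-[3,4,5-tris(benzyloxy)phenyl]chroman-3-yl]borane (boron trans to the C4 aryl and cis to the new C2–H; same spatial arrangement as 14, the descriptor at C2 differs only through the priority of boron) | C(c1ccccc1)Oc1ccc2c(c1)O[C@H](c1cc(OCc3ccccc3)c(OCc3ccccc3)c(OCc3ccccc3)c1)[C@@H](B)[C@@H]2c1c(Br)cc(OCc3ccccc3)c(OCc3ccccc3)c1OCc1ccccc1 | intermediate (not isolated)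
14 | (2R,3S,4S)-7-(benzyloxy)-4-[6-bromo-2,3,4-tris(benzyloxy)phenyl]-2-[3,4,5-tris(benzyloxy)phenyl]chroman-3-ol | C(c1ccccc1)Oc1ccc2c(c1)O[C@H](c1cc(OCc3ccccc3)c(OCc3ccccc3)c(OCc3ccccc3)c1)[C@@H](O)[C@@H]2c1c(Br)cc(OCc3ccccc3)c(OCc3ccccc3)c1OCc1ccccc1 | intermediate
15 | (2R,3S,4S)-3,7-bis(benzyloxy)-4-[6-bromo-2,3,4-tris(benzyloxy)phenyl]-2-[3,4,5-tris(benzyloxy)phenyl]chromane | C(c1ccccc1)Oc1ccc2c(c1)O[C@H](c1cc(OCc3ccccc3)c(OCc3ccccc3)c(OCc3ccccc3)c1)[C@@H](OCc1ccccc1)[C@@H]2c1c(Br)cc(OCc3ccccc3)c(OCc3ccccc3)c1OCc1ccccc1 | intermediate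
16 | {3,4,5-tris(benzyloxy)-2-[(2R,3S,4S)-3,7-bis(benzyloxy)-2-[3,4,5-tris(benzyloxy)phenyl]chroman-4-yl]phenyl}lithium | C(c1ccccc1)Oc1ccc2c(c1)O[C@H](c1cc(OCc3ccccc3)c(OCc3ccccc3)c(OCc3ccccc3)c1)[C@@H](OCc1ccccc1)[C@@H]2c1c([Li])cc(OCc3ccccc3)c(OCc3ccccc3)c1OCc1ccccc1 | intermediate (not isolated)
17 | 3,4,5-tris(benzyloxy)-2-[(2R,3S,4S)-3,7-bis(benzyloxy)-2-[3,4,5-tris(benzyloxy)phenyl]chroman-4-yl]benzaldehyde | C(c1ccccc1)Oc1ccc2c(c1)O[C@H](c1cc(OCc3ccccc3)c(OCc3ccccc3)c(OCc3ccccc3)c1)[C@@H](OCc1ccccc1)[C@@H]2c1c(C=O)cc(OCc3ccccc3)c(OCc3ccccc3)c1OCc1ccccc1 | intermediate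
18 | 2,4-dihydroxyacetophenone | CC(=O)c1ccc(O)cc1O | starting material
19 | 1-[4-(benzyloxy)-2-hydroxyphenyl]ethan-1-one | CC(=O)c1ccc(OCc2ccccc2)cc1O | intermediate
20 | 1-[4-(benzyloxy)-2-(methoxymethoxy)phenyl]ethan-1-one | CC(=O)c1ccc(OCc2ccccc2)cc1OCOC | intermediate
21 | (2E)-1-[4-(benzyloxy)-2-(methoxymethoxy)phenyl]-3-{3,4,5-tris(benzyloxy)-2-[(2R,3S,4S)-3,7-bis(benzyloxy)-2-[3,4,5-tris(benzyloxy)phenyl]chroman-4-yl]phenyl}prop-2-en-1-one | C(c1ccccc1)Oc1ccc2c(c1)O[C@H](c1cc(OCc3ccccc3)c(OCc3ccccc3)c(OCc3ccccc3)c1)[C@@H](OCc1ccccc1)[C@@H]2c1c(/C=C/C(=O)c3ccc(OCc4ccccc4)cc3OCOC)cc(OCc3ccccc3)c(OCc3ccccc3)c1OCc1ccccc1 | intermediate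
22 | [4-(benzyloxy)-2-(methoxymethoxy)phenyl][(2R,3S)-3-{3,4,5-tris(benzyloxy)-2-[(2R,3S,4S)-3,7-bis(benzyloxy)-2-[3,4,5-tris(benzyloxy)phenyl]chroman-4-yl]phenyl}oxiran-2-yl]methanone | C(c1ccccc1)Oc1ccc2c(c1)O[C@H](c1cc(OCc3ccccc3)c(OCc3ccccc3)c(OCc3ccccc3)c1)[C@@H](OCc1ccccc1)[C@@H]2c1c([C@H]3[C@H](C(=O)c4ccc(OCc5ccccc5)cc4OCOC)O3)cc(OCc3ccccc3)c(OCc3ccccc3)c1OCc1ccccc1 | intermediate
23 | [4-(benzyloxy)-2-hydroxyphenyl][(2R,3S)-3-{3,4,5-tris(benzyloxy)-2-[(2R,3S,4S)-3,7-bis(benzyloxy)-2-[3,4,5-tris(benzyloxy)phenyl]chroman-4-yl]phenyl}oxiran-2-yl]methanone | C(c1ccccc1)Oc1ccc2c(c1)O[C@H](c1cc(OCc3ccccc3)c(OCc3ccccc3)c(OCc3ccccc3)c1)[C@@H](OCc1ccccc1)[C@@H]2c1c([C@H]3[C@H](C(=O)c4ccc(OCc5ccccc5)cc4O)O3)cc(OCc3ccccc3)c(OCc3ccccc3)c1OCc1ccccc1 | intermediate (not isolated)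
24 | (2R,3R)-7-(benzyloxy)-3-hydroxy-2-{3,4,5-tris(benzyloxy)-2-[(2R,3S,4S)-3,7-bis(benzyloxy)-2-[3,4,5-tris(benzyloxy)phenyl]chroman-4-yl]phenyl}chroman-4-one | C(c1ccccc1)Oc1ccc2c(c1)O[C@H](c1cc(OCc3ccccc3)c(OCc3ccccc3)c(OCc3ccccc3)c1)[C@@H](OCc1ccccc1)[C@@H]2c1c([C@H]3Oc4cc(OCc5ccccc5)ccc4C(=O)[C@@H]3O)cc(OCc3ccccc3)c(OCc3ccccc3)c1OCc1ccccc1 | intermediate
25 | (2R,3R)-2-{2-[(2R,3S,4S)-3,7-dihydroxy-2-(3,4,5-trihydroxyphenyl)chroman-4-yl]-3,4,5-trihydroxyphenyl}-3,7-dihydroxychroman-4-one | Oc1ccc2c(c1)O[C@H](c1cc(O)c(O)c(O)c1)[C@@H](O)[C@@H]2c1c([C@H]3Oc4cc(O)ccc4C(=O)[C@@H]3O)cc(O)c(O)c1O | intermediate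
26 | (2R,3S,4R)-2-{2-[(2R,3S,4S)-3,7-dihydroxy-2-(3,4,5-trihydroxyphenyl)chroman-4-yl]-3,4,5-trihydroxyphenyl}chromane-3,4,7-triol | Oc1ccc2c(c1)O[C@H](c1cc(O)c(O)c(O)c1)[C@@H](O)[C@@H]2c1c([C@H]2Oc3cc(O)ccc3[C@@H](O)[C@@H]2O)cc(O)c(O)c1O | target

## Step count and least certain steps

- **Total:** 16 steps.
- **Longest linear sequence:** 12 steps (3 → 4 → 5 → 8 → 12 → 14 → 15 → 17 → 21 → 22 → 24 → 25 → 26; steps 2, 3, 4, 6, 7, 8, 9, 12, 13, 14, 15, 16).
- Compounds 2 and 19 are also catalogue items; buying them would remove steps 1 and 10.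

**Step 6 (key step, proposed new method).**
- **What may go wrong:** poor enantioface selection, because the alkyne offers no second contact to the catalyst and both faces of the methide carbon are flanked by an ortho substituent of the twisted hub ring. C–C bond formation may also be slow with this modest π-nucleophile, which would let 11 condense with ring A of unreacted 8 or let the alkyne hydrate. The enol ether product may be hydrolysed by the acid.
- **Fallback (known chemistry only):** starting from 8 and 10, the annulation would be run with an achiral acid (CF3SO3H, 5 mol %, CH2Cl2, −40 °C) to give the racemic 4H-chromene F1. Hydroboration–oxidation as in step 7 would give the racemic 2,3-trans-3,4-trans alcohol F2. Acylation with (S)-2-methoxy-2-phenylacetic acid (DCC, DMAP, CH2Cl2) would give two diastereomeric esters, the (2R,3S,4S) ester F3 and the (2S,3R,4R) ester F4, to be separated by chromatography or crystallisation. LiOH (THF/MeOH/H2O) would cleave F3 to 14, where the route is rejoined. The price is two more steps and half of the material.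

**Step 4.**
- **What may go wrong:** loss of LiBr from 6 (aryne formation) before it has added to the deactivated phenolate aldehyde 7, or incomplete metalation.
- **Fallback:** starting from 5, N-bromosuccinimide (MeCN, rt) should brominate the activated position next to the existing bromine to give 4,5-dibromo-1,2,3-tris(benzyloxy)benzene F5. i-PrMgCl·LiCl (THF, −20 °C) should exchange selectively the bromine flanked by the ether oxygen, giving the arylmagnesium chloride F6, which can be warmed to 0 °C without aryne formation. F6 is added to 7, and the route is rejoined at 8.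

**Step 7.**
- **What may go wrong:** β-elimination of the C3 borane with the ring oxygen (opening of ring C), or addition from the face of the C4 aryl.
- **Fallback:** starting from 12, dimethyldioxirane in acetone/MeOH at −40 °C should epoxidise the enol ether anti to the C4 aryl, and methanol opens the epoxy acetal to the 2-methoxychroman-3-ol F7. Et3SiH with BF3·OEt2 (CH2Cl2, −78 °C) should ionise the ketal to the 2-aryl oxocarbenium ion and deliver hydride axially, so that the C2 aryl becomes equatorial. This gives 14, where the route is rejoined.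

**Step 13.**
- **What may go wrong:** low conversion, because the bulky ortho-substituted enone may not fit the peptide catalyst, or weak face selection.
- **Fallback:** starting from 21, plain Weitz–Scheffer epoxidation (H2O2, aq NaOH, THF/MeOH, 0 °C) would give 22 together with the (2S,3R)-epoxide diastereomer F8. The two differ as diastereomers because of the upper triad and would be separated by chromatography; 22 goes on and the route is rejoined there.

**Step 14.**
- **What may go wrong:** acyl or aryl migration in the opened epoxide, capture of the benzylic carbon by methanol, or partial loss of configuration at C2.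
- **Fallback:** starting from 22, the epoxide would be opened in a separate operation with benzyl mercaptan and SnCl4 (CH2Cl2, −20 °C, kept cold to spare the benzyl ethers). This also removes the methoxymethyl group and gives the β-benzylsulfanyl α-hydroxy ketone F9. AgBF4 (CH2Cl2, 0 °C) would then activate the sulfide as a leaving group for closure by the phenol to the more stable trans isomer 24, where the route is rejoined.

## Further compounds

F1 | step 6 | rac-7-(benzyloxy)-4-[6-bromo-2,3,4-tris(benzyloxy)phenyl]-2-[3,4,5-tris(benzyloxy)phenyl]-4H-chromene | C(c1ccccc1)Oc1ccc2c(c1)OC(c1cc(OCc3ccccc3)c(OCc3ccccc3)c(OCc3ccccc3)c1)=CC2c1c(Br)cc(OCc3ccccc3)c(OCc3ccccc3)c1OCc1ccccc1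
F2 | step 6 | racemic 2,3-trans-3,4-trans 7-(benzyloxy)-4-[6-bromo-2,3,4-tris(benzyloxy)phenyl]-2-[3,4,5-tris(benzyloxy)phenyl]chroman-3-ol, (2R,3S,4S) and (2S,3R,4R) in equal amounts | C(c1ccccc1)Oc1ccc2c(c1)O[C@H](c1cc(OCc3ccccc3)c(OCc3ccccc3)c(OCc3ccccc3)c1)[C@@H](O)[C@@H]2c1c(Br)cc(OCc3ccccc3)c(OCc3ccccc3)c1OCc1ccccc1.C(c1ccccc1)Oc1ccc2c(c1)O[C@@H](c1cc(OCc3ccccc3)c(OCc3ccccc3)c(OCc3ccccc3)c1)[C@H](O)[C@H]2c1c(Br)cc(OCc3ccccc3)c(OCc3ccccc3)c1OCc1ccccc1
F3 | step 6 | (2R,3S,4S)-7-(benzyloxy)-4-[6-bromo-2,3,4-tris(benzyloxy)phenyl]-2-[3,4,5-tris(benzyloxy)phenyl]chroman-3-yl (2S)-2-methoxy-2-phenylacetate | C(c1ccccc1)Oc1ccc2c(c1)O[C@H](c1cc(OCc3ccccc3)c(OCc3ccccc3)c(OCc3ccccc3)c1)[C@@H](OC(=O)[C@@H](OC)c1ccccc1)[C@@H]2c1c(Br)cc(OCc3ccccc3)c(OCc3ccccc3)c1OCc1ccccc1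
F4 | step 6 | (2S,3R,4R)-7-(benzyloxy)-4-[6-bromo-2,3,4-tris(benzyloxy)phenyl]-2-[3,4,5-tris(benzyloxy)phenyl]chroman-3-yl (2S)-2-methoxy-2-phenylacetate | C(c1ccccc1)Oc1ccc2c(c1)O[C@@H](c1cc(OCc3ccccc3)c(OCc3ccccc3)c(OCc3ccccc3)c1)[C@H](OC(=O)[C@@H](OC)c1ccccc1)[C@H]2c1c(Br)cc(OCc3ccccc3)c(OCc3ccccc3)c1OCc1ccccc1
F5 | step 4 | 4,5-dibromo-1,2,3-tris(benzyloxy)benzene | Brc1cc(OCc2ccccc2)c(OCc2ccccc2)c(OCc2ccccc2)c1Br
F6 | step 4 | [6-bromo-2,3,4-tris(benzyloxy)phenyl]magnesium chloride | Cl[Mg]c1c(Br)cc(OCc2ccccc2)c(OCc2ccccc2)c1OCc1ccccc1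
F7 | step 7 | (3S,4S)-7-(benzyloxy)-4-[6-bromo-2,3,4-tris(benzyloxy)phenyl]-2-methoxy-2-[3,4,5-tris(benzyloxy)phenyl]chroman-3-ol (both C2 anomers) | C(c1ccccc1)Oc1ccc2c(c1)OC(OC)(c1cc(OCc3ccccc3)c(OCc3ccccc3)c(OCc3ccccc3)c1)[C@@H](O)[C@@H]2c1c(Br)cc(OCc3ccccc3)c(OCc3ccccc3)c1OCc1ccccc1
F8 | step 13 | [4-(benzyloxy)-2-(methoxymethoxy)phenyl][(2S,3R)-3-{3,4,5-tris(benzyloxy)-2-[(2R,3S,4S)-3,7-bis(benzyloxy)-2-[3,4,5-tris(benzyloxy)phenyl]chroman-4-yl]phenyl}oxiran-2-yl]methanone | C(c1ccccc1)Oc1ccc2c(c1)O[C@H](c1cc(OCc3ccccc3)c(OCc3ccccc3)c(OCc3ccccc3)c1)[C@@H](OCc1ccccc1)[C@@H]2c1c([C@@H]3[C@@H](C(=O)c4ccc(OCc5ccccc5)cc4OCOC)O3)cc(OCc3ccccc3)c(OCc3ccccc3)c1OCc1ccccc1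
F9 | step 14 | (2S)-3-(benzylsulfanyl)-1-[4-(benzyloxy)-2-hydroxyphenyl]-2-hydroxy-3-{3,4,5-tris(benzyloxy)-2-[(2R,3S,4S)-3,7-bis(benzyloxy)-2-[3,4,5-tris(benzyloxy)phenyl]chroman-4-yl]phenyl}propan-1-one (both C3 epimers) | C(c1ccccc1)Oc1ccc2c(c1)O[C@H](c1cc(OCc3ccccc3)c(OCc3ccccc3)c(OCc3ccccc3)c1)[C@@H](OCc1ccccc1)[C@@H]2c1c(C(SCc3ccccc3)[C@@H](O)C(=O)c3ccc(OCc4ccccc4)cc3O)cc(OCc3ccccc3)c(OCc3ccccc3)c1OCc1ccccc1
A1 | alternative 1 | 5,6-bis(benzyloxy)-2-[(2R,3S,4S)-3,7-bis(benzyloxy)-2-[3,4,5-tris(benzyloxy)phenyl]chroman-4-yl]-3-{[(tert-butyldimethylsilyl)oxy]methyl}phenol | C(c1ccccc1)Oc1ccc2c(c1)O[C@H](c1cc(OCc3ccccc3)c(OCc3ccccc3)c(OCc3ccccc3)c1)[C@@H](OCc1ccccc1)[C@@H]2c1c(CO[Si](C)(C)C(C)(C)C)cc(OCc3ccccc3)c(OCc3ccccc3)c1O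
A2 | alternative 1 | 2,3-bis(benzyloxy)-4-[(1Z)-1-{(2R,3S,4R)-3,7-bis(benzyloxy)-2-[3,4,5-tris(benzyloxy)phenyl]chroman-4-yl}-3-[(tert-butyldimethylsilyl)oxy]prop-1-en-2-yl]cyclobut-2-en-1-one (either epimer at the ring sp3 carbon) | C(c1ccccc1)Oc1ccc2c(c1)O[C@H](c1cc(OCc3ccccc3)c(OCc3ccccc3)c(OCc3ccccc3)c1)[C@@H](OCc1ccccc1)[C@@H]2/C=C(CO[Si](C)(C)C(C)(C)C)/C1C(=O)C(OCc3ccccc3)=C1OCc1ccccc1
A3 | alternative 2 | (2R,3S,4S)-7-(benzyloxy)-4-[6-bromo-2,3,4-tris(benzyloxy)phenyl]-2-[3,4,5-tris(benzyloxy)phenyl]chroman-3-ol (identical with 14) | C(c1ccccc1)Oc1ccc2c(c1)O[C@H](c1cc(OCc3ccccc3)c(OCc3ccccc3)c(OCc3ccccc3)c1)[C@@H](O)[C@@H]2c1c(Br)cc(OCc3ccccc3)c(OCc3ccccc3)c1OCc1ccccc1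
A4 | alternative 2 | 1-(benzyloxy)-3-{(R)-[(2S,3R)-3-[6-bromo-2,3,4-tris(benzyloxy)phenyl]oxiran-2-yl][3,4,5-tris(benzyloxy)phenyl]methoxy}benzene | C(c1ccccc1)Oc1cccc(c1)O[C@H](c1cc(OCc2ccccc2)c(OCc2ccccc2)c(OCc2ccccc2)c1)[C@H]1O[C@@H]1c1c(Br)cc(OCc2ccccc2)c(OCc2ccccc2)c1OCc1ccccc1
A5 | alternative 3 | (2R,3R)-7-(benzyloxy)-3-hydroxy-2-{3,4,5-tris(benzyloxy)-2-[(2R,3S,4S)-3,7-bis(benzyloxy)-2-[3,4,5-tris(benzyloxy)phenyl]chroman-4-yl]phenyl}chroman-4-one (identical with 24) | C(c1ccccc1)Oc1ccc2c(c1)O[C@H](c1cc(OCc3ccccc3)c(OCc3ccccc3)c(OCc3ccccc3)c1)[C@@H](OCc1ccccc1)[C@@H]2c1c([C@H]3Oc4cc(OCc5ccccc5)ccc4C(=O)[C@@H]3O)cc(OCc3ccccc3)c(OCc3ccccc3)c1OCc1ccccc1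
A6 | alternative 3 | [4-(benzyloxy)-2-(methoxymethoxy)phenyl][(2R,3S)-3-{3,4,5-tris(benzyloxy)-2-[(2R,3S,4S)-3,7-bis(benzyloxy)-2-[3,4,5-tris(benzyloxy)phenyl]chroman-4-yl]phenyl}oxiran-2-yl]methanone (identical with 22) | C(c1ccccc1)Oc1ccc2c(c1)O[C@H](c1cc(OCc3ccccc3)c(OCc3ccccc3)c(OCc3ccccc3)c1)[C@@H](OCc1ccccc1)[C@@H]2c1c([C@H]3[C@H](C(=O)c4ccc(OCc5ccccc5)cc4OCOC)O3)cc(OCc3ccccc3)c(OCc3ccccc3)c1OCc1ccccc1
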